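## Structural features

The target is a daucane sesquiterpene ester. A cyclopentane (C1–C5) is trans-fused through the C1–C5 bond to a cycloheptene (C1, C5, C6–C10), and the C6 oxygen carries a 2-hydroxybenzoate. The numbering used throughout is: C1 methyl-bearing fusion carbon, C4 isopropyl carbinol, C5 fusion CH, C6 ester carbon, C8 methyl-bearing alkene carbon; names built on "dauc-" use it.

Four stereocentres are contiguous: quaternary C1 (R), tertiary carbinol C4 (R), C5 (S) and C6 (S). H5 is anti to the C1 methyl, the C4 hydroxyl is cis to the C1 methyl and to the C5–C6 bond, and O6 is cis to H5, so the two oxygens are 1,3-anti.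

The fragile parts are the tertiary C4 alcohol (open to retro-aldol cleavage or dehydration whenever C6 is a ketone), the aryl ester with its free ortho-phenol, and the trisubstituted C8=C9 alkene, which must be placed regioselectively. The real difficulty is the quaternary C1 at the ring fusion, flanked by C5 and lying in a seven-membered ring.

The key step exploits that C10 lies between C1 and C9 while C6 bears oxygen next to C5. With C9 at the carbonyl level and C5=C1 as the alkene of a cyclopentene, the atoms C10=C9–O–C6–C5=C1 form an allyl vinyl ether folded into an oxolane. A (3,3) shift then makes C1–C10, the seven-membered ring and the quaternary centre together. The C9 ketone and C5=C6 alkene it leaves are the handles for C8=C9 and for the C6 oxygen.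

## Logic of the disconnections

**28 ⇒ 26 + 27.** The acyl–O6 bond is cut. The ester with its free phenol is the most base-sensitive part, so it goes on last. This reduces the problem to the diol core plus a seven-carbon aryl unit. The forward step must acylate the secondary C6 hydroxyl in the presence of the tertiary one without a phenol protecting group; 27 does this because its opening by an alkoxide releases the phenol directly.

**26 ⇒ 24 ⇒ 22 ⇒ 21.** The C8=C9 alkene is traced back to a C9 ketone (the C9–H bond is exchanged for C9–O through 24). The reason is that C9 is exactly where the key step leaves a carbonyl. The gain is that no alkene has to be carried through the earlier oxidations and reductions. The demand is enolisation toward C8 and not C10, met by equilibrating silyl enol ether formation to 22 and regiospecific conversion into 24; the hydroxyls are masked in the same operation.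

**21 ⇒ 20 ⇒ 19 ⇒ 18 ⇒ 17 ⇒ 15.** The C6–H and C5–H bonds are removed. C6 comes from a ketone by reduction, C5 by equilibration, and both ketones of 19 from the alcohols of 18 and 17, which arise from 15 by reduction at C9 and addition of H and OH across C5=C6. Cutting here means the facial course of the alkene addition need not be controlled and no ketal or hydroxyl protection is needed. The gain is that 15 has only C1 and C4 as fixed stereocentres. The demand is that the trans fusion in 20 is the thermodynamic epimer and that the free C4 hydroxyl delivers hydride to C6 only.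

**15 ⇒ 14.** C1–C10 is cut and C6–O reconnected (retro-Claisen). This removes the quaternary centre and the seven-membered ring in one move. The gain is an oxolane attached to a cyclopentene, with secondary C6 as the only new stereocentre to set. The demand is a suprafacial shift that passes the C6 configuration to C1, and conditions free of acid.

**14 ⇒ 13 ⇒ 11 ⇒ 9.** The exocyclic C9=C10 bond is cut back to the lactone carbonyl of 13, the lactone C9–O bond to the 1,4-diol 11, and the primary hydroxyl to the terminal alkene of 9. C10 arrives as a one-carbon unit only after all oxidation is done, so the acid-sensitive enol ether exists for one step. C8 is left uncontrolled because it is erased in 22. The demand is methylenation without acid or strong base, and oxidation of the primary hydroxyl before the hindered secondary one.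

**9 ⇒ 5 + 6.** The C6–C7 bond is cut. This is the only stereocentre that a reagent must set, and the cut gives an aldehyde and a four-carbon nucleophile. The demand is reagent-controlled addition to a hindered enal.

**5 ⇒ 4 ⇒ 2 ⇒ 1.** The C5=C1 bond is cut (aldol condensation) and the two carbonyls of 4 are rejoined as the ring alkene of 1. C4 then comes from the chiral pool with the right configuration. The demand is that the aldehyde α-carbon, not the ketone, acts as nucleophile, and that the β-silyloxy aldehyde does not eliminate.

## Other disconnections considered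

**Alternative 1:** The cuts are C5–C6 and C1–C10 on a preformed cyclopentene. The tertiary cyclopentenol A1 would be converted into its (bromomethyl)dimethylsilyl ether A2. With AIBN and allyltributylstannane, the α-silyl radical should close 5-exo onto C5, and the tertiary C1 radical should be allylated anti to the new oxasilolane, giving A3.
- In favour: two C–C bonds and two stereocentres (C5, C1) form in one operation. The C4 oxygen acts as the control element and not as a protected spectator. C5 is set kinetically in the trans relationship to C10, with no equilibration; on this point the alternative is better than the chosen plan.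
- Against: the seven-membered ring is not made. A3 still needs Tamao oxidation, oxidation to the C6 aldehyde, a stereoselective methallyl addition and a ring-closing metathesis to a trisubstituted cycloheptene (second-generation Grubbs catalyst). A1 is not a chiral-pool compound. Intermolecular allyl transfer to a hindered tertiary radical is slow and tin-intensive.
- Comparison: in structure, both plans relay chirality into C1, but the chosen plan closes the large ring in the same step. In mechanism, the radical cascade is diastereoselective whereas the Claisen shift is stereospecific. In step count, the alternative would probably be shorter from A1 onward, and is the better one if A1 were in hand enantiopure.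

**Alternative 2:** The cut is C1–C5, traced back to a C1–C6 bond of a decalin. With TiCl4 or Et2AlCl, the epoxy alcohol A4 (or its silyl ether) should open at C5–O while C1 migrates from C6 to C5, contracting one ring and expanding the other to give hydroxy ketone A5.
- In favour: A5 already has C1, C4, C5 and the C8=C9 alkene in place, so only a directed reduction and the acylation remain. Here the alternative is clearly better than the chosen plan after the key step: no enol regiochemistry and no C5 equilibration. The anti migration is stereospecific, equal to the chosen key step.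
- Against: the burden moves to A4, a trans-decalin with angular methyl, angular hydroxyl and an epoxide anti to that hydroxyl, so hydroxyl-directed epoxidation would give the wrong face. The Lewis acid may ionise the more substituted C4–O bond instead. A5 is a Lewis-acid-sensitive β-hydroxy ketone.
- Comparison: the end game is shorter, the front end longer and without a chiral-pool anchor; the overall step count is probably similar.

**Alternative 3:** The cut is C1–C2 on a preformed seven-membered ring. With Sc(OTf)3 or FeCl3, dienone A6 should close conrotatorily and lose H6 to give A7. A6 is drawn with the C6 configuration assumed to steer closure anti to the silyloxy group.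
- In favour: the step is catalytic. C6 is already at the ketone level and C8=C9 is in place, so no hydroboration–oxidation and no enol triflate are needed; on redox economy the alternative is better.
- Against: an unpolarised vinyl ketone that must form a quaternary carbon cyclises reluctantly and can polymerise. Torquoselectivity rests on one allylic stereocentre that is then destroyed, so the absolute configuration depends on diastereoselection. The site of proton loss must be controlled. C4 must later be made by isopropyl addition to a hindered, enolisable ketone.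
- Comparison: both key steps are pericyclic, but the chosen one transfers chirality stereospecifically from a reagent-set centre, which is its advantage. The step count could be lower for the alternative, with more steps of uncertain selectivity.

Key step: step 8

Assumption: (S)-terpinen-4-ol of high enantiomeric purity is taken as a commercial material; it maps onto (4R) of the target because only the CIP ranking changes.
Assumption: C8 is formed without control in step 5 and stays an epimer mixture from 10 to 21 (C5, C6 and C9 likewise in 16–19); such centres carry no descriptor in the SMILES and all converge later.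
Assumption: for a suprafacial shift with a ring-enforced cis C5=C6 alkene, (6S) in 14 corresponds to (1R) in 15.

## Route

Step 1
Reactants: 1 (S)-terpinen-4-ol
Product: 2 (S)-terpinen-4-ol triethylsilyl ether
Conditions: Et3SiOTf, 2,6-lutidine, CH2Cl2, 0 °C → rt
Reagents that add atoms: triethylsilyl trifluoromethanesulfonate, CC[Si](CC)(CC)OS(=O)(=O)C(F)(F)F
Why: Silylation of a tertiary alcohol needs the silyl triflate; the ether blocks retro-aldol and dehydration in steps 2–3 and the C4 stereocentre is untouched.

Step 2
Reactants: 2 (S)-terpinen-4-ol triethylsilyl ether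
Product: 4 (3S)-6-oxo-3-(propan-2-yl)-3-(triethylsilyloxy)heptanal, via ozonide 3 (not isolated)
Conditions: O3, CH2Cl2, −78 °C; PPh3, −78 °C → rt
Reagents that add atoms: ozone, [O-][O+]=O
Why: Ozonolysis of the only alkene (cycloaddition, cycloreversion, recombination to the ozonide, reduction by the phosphine) gives the methyl ketone and the aldehyde; the silyl ether is inert.

Step 3
Reactants: 4 (3S)-6-oxo-3-(propan-2-yl)-3-(triethylsilyloxy)heptanal
Product: 5 (5R)-2-methyl-5-(propan-2-yl)-5-(triethylsilyloxy)cyclopent-1-ene-1-carbaldehyde
Conditions: piperidine (0.3 equiv), AcOH (0.3 equiv), benzene, 80 °C, 4 Å sieves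
Reagents that add atoms: none
Why: Amine-catalysed intramolecular aldol condensation: the aldehyde-derived enamine carbon (future C5) attacks the methyl ketone in a 5-exo closure and water is lost to the tetrasubstituted enal; the buffered medium disfavours β-elimination of the silyloxy group and the hydroxide-type pathway from the ketone enolate.

Step 4
Reactants: 5 (5R)-2-methyl-5-(propan-2-yl)-5-(triethylsilyloxy)cyclopent-1-ene-1-carbaldehyde, 6 2-methylallylmagnesium chloride
Product: 9 (1S)-3-methyl-1-[(5R)-2-methyl-5-(propan-2-yl)-5-(triethylsilyloxy)cyclopent-1-en-1-yl]but-3-en-1-ol, via B-(2-methylallyl)diisopinocampheylborane 7 (not isolated), via diisopinocampheylborinate 8 (not isolated)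
Conditions: (−)-Ipc2BOMe [(+)-α-pinene series], 6, Et2O, −78 °C → rt; 5, Et2O, −78 °C; NaOH, H2O2, 0 °C → rt
Reagents that add atoms: 2-methylallylmagnesium chloride (6), CC(=C)C[Mg]Cl
Why: Brown methallylboration through a chair six-membered transition state with the aldehyde substituent equatorial; C6 is set by the reagent, and the borane of this pinene series gives the (S)-alcohols from sp2-substituted aldehydes, which corresponds to (6S) here (the antipodal borane would be used if the opposite sense were found).

Step 5
Reactants: 9 (1S)-3-methyl-1-[(5R)-2-methyl-5-(propan-2-yl)-5-(triethylsilyloxy)cyclopent-1-en-1-yl]but-3-en-1-ol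
Product: 11 (4S)-2-methyl-4-[(5R)-2-methyl-5-(propan-2-yl)-5-(triethylsilyloxy)cyclopent-1-en-1-yl]butane-1,4-diol, via B-alkyl-9-BBN adduct 10 (not isolated)
Conditions: 9-BBN (2.5 equiv), THF, 0 °C → rt; NaOH, H2O2, 0 °C → rt
Reagents that add atoms: hydrogen peroxide, OO
Why: Anti-Markovnikov hydroboration–oxidation of the 1,1-disubstituted alkene; the tetrasubstituted ring alkene does not react with 9-BBN, and C8 forms as a mixture that is erased later.

Step 6
Reactants: 11 (4S)-2-methyl-4-[(5R)-2-methyl-5-(propan-2-yl)-5-(triethylsilyloxy)cyclopent-1-en-1-yl]butane-1,4-diol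
Product: 13 (5S)-3-methyl-5-[(5R)-2-methyl-5-(propan-2-yl)-5-(triethylsilyloxy)cyclopent-1-en-1-yl]oxolan-2-one, via lactol 12 (not isolated)
Conditions: TEMPO (0.2 equiv), PhI(OAc)2 (2.5 equiv), CH2Cl2, rt
Reagents that add atoms: none
Why: Oxoammonium oxidation takes the primary alcohol first; the hindered C6 hydroxyl is captured as the lactol, which is oxidised on to the γ-lactone (oxidative lactonisation of a 1,4-diol).

Step 7
Reactants: 13 (5S)-3-methyl-5-[(5R)-2-methyl-5-(propan-2-yl)-5-(triethylsilyloxy)cyclopent-1-en-1-yl]oxolan-2-one
Product: 14 (5S)-3-methyl-2-methylidene-5-[(5R)-2-methyl-5-(propan-2-yl)-5-(triethylsilyloxy)cyclopent-1-en-1-yl]oxolane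
Conditions: Cp2TiMe2 (2.5 equiv), toluene, 65 °C, dark; filtration through Et3N-deactivated basic alumina
Reagents that add atoms: Cp2TiMe2 (dimethyltitanocene), C[Ti](C)(C1C=CC=C1)C1C=CC=C1
Why: Petasis methylenation: thermal loss of methane gives the titanium methylidene, which converts the lactone carbonyl into the exocyclic enol ether under non-acidic, non-basic conditions that the silyl ether and C6 tolerate.

Step 8
Reactants: 14 (5S)-3-methyl-2-methylidene-5-[(5R)-2-methyl-5-(propan-2-yl)-5-(triethylsilyloxy)cyclopent-1-en-1-yl]oxolane
Product: 15 (1R,4R)-4-(triethylsilyloxy)dauc-5-en-9-one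
Conditions: toluene (0.02 M, degassed), Et3N (0.1 equiv), base-washed sealed tube, 180 °C
Reagents that add atoms: none
Why: Concerted (3,3) sigmatropic shift of the allyl vinyl ether C10=C9–O–C6–C5=C1: C1–C10 forms as C6–O breaks, the oxolane grows by two carbons into the cyclohept-4-enone and C9 emerges as the ketone; the closest known reaction type is the thermal Claisen ring expansion of 2-methylidene-5-vinyloxolanes to cyclohept-4-enones. The seven-membered ring is closed as a ring expansion inside a bicyclic boat transition state, the only geometry open when the O and C9 termini are tied in a five-membered ring, and for the same reason the new C5=C6 alkene can only be cis in the ring. The one new stereocentre, quaternary C1, is controlled by C6: bond making at C1 and bond breaking at C6 are suprafacial on the allyl unit, and with C7 forced to the C1 side of the forming alkene the (6S) ether delivers C10 to the face of C1 anti to the C4 silyloxy group, giving (1R). C4 does not decide the sense of induction and only affects the rate, since the isopropyl group lies on the face that is approached. The step needs periselectivity over proton-catalysed migration of the exocyclic double bond into the oxolane ring, secured by the amine-buffered, acid-free medium; chemoselectivity is inherent because 14 holds a single allyl vinyl ether. The fully substituted allyl terminus explains the high temperature, and C8 is a spectator that stays an epimer mixture.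

Step 9
Reactants: 15 (1R,4R)-4-(triethylsilyloxy)dauc-5-en-9-one
Product: 17 4-O-triethylsilyldaucane-4,6,9-triol, via borane adduct 16 (not isolated)
Conditions: BH3·THF (4 equiv), THF, 0 → 45 °C; NaOH, H2O2, 0 → 40 °C
Reagents that add atoms: hydrogen peroxide, OO
Why: Borane reduces the C9 ketone and hydroborates C5=C6 with boron on the less substituted C6; the configurations formed at C5, C6 and C9 are immaterial because all three are reset in steps 11–16, so no ketal is needed.

Step 10
Reactants: 17 4-O-triethylsilyldaucane-4,6,9-triol
Product: 18 daucane-4,6,9-triol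
Conditions: Bu4NF (3 equiv), THF, 50 °C
Reagents that add atoms: none
Why: Fluoride cleavage of the tertiary silyl ether, done while no ketone is present so that no β-oxygenated ketone meets basic fluoride.

Step 11
Reactants: 18 daucane-4,6,9-triol
Product: 19 4-hydroxydaucane-6,9-dione as C5 epimer mixture
Conditions: Dess–Martin periodinane (3 equiv), NaHCO3, CH2Cl2, 0 °C → rt
Reagents that add atoms: none
Why: Dess–Martin oxidation takes both secondary alcohols and cannot touch the tertiary C4 hydroxyl; the buffered neutral medium spares the β-hydroxy ketone.

Step 12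
Reactants: 19 4-hydroxydaucane-6,9-dione as C5 epimer mixture
Product: 20 trans-fused 4-hydroxydaucane-6,9-dione (H5 anti to the C1 methyl)
Conditions: DBU (0.3 equiv), CH2Cl2, rt
Reagents that add atoms: none
Why: Base-mediated epimerisation through the C5–C6 enolate; the trans-fused epimer, with C6 cis to the hydrogen-bonding C4 hydroxyl and anti to isopropyl, is expected to be the thermodynamic one, and the weak amidine base keeps the alkoxide concentration too low for retro-aldol cleavage.

Step 13
Reactants: 20 trans-fused 4-hydroxydaucane-6,9-dione
Product: 21 (1R,4R,5S,6S)-4,6-dihydroxydaucan-9-one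
Conditions: Me4NBH(OAc)3 (5 equiv), MeCN/AcOH 1:1, −20 → 0 °C; aq. sodium potassium tartrate
Reagents that add atoms: none
Why: Evans–Saksena hydroxyl-directed reduction: the C4 hydroxyl exchanges onto boron and delivers hydride to the C6 carbonyl face turned toward O4, giving the 1,3-anti diol with (6S); the C9 ketone has no β-hydroxyl and is not reduced by this weak hydride.

Step 14
Reactants: 21 (1R,4R,5S,6S)-4,6-dihydroxydaucan-9-one
Product: 22 4,6,9-tris(trimethylsilyloxy)dauc-8-ene
Conditions: Me3SiCl (6 equiv), NaI (6 equiv), Et3N (8 equiv), MeCN, rt → 40 °C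
Reagents that add atoms: chlorotrimethylsilane, C[Si](C)(C)Cl
Why: Iodotrimethylsilane made in the flask silylates both hydroxyls and forms the silyl enol ether under equilibrating conditions; the more substituted C8=C9 isomer, which also avoids a double bond next to quaternary C1, is expected, and both C8 epimers converge.

Step 15
Reactants: 22 4,6,9-tris(trimethylsilyloxy)dauc-8-ene
Product: 24 4,6-bis(trimethylsilyloxy)dauc-8-en-9-yl trifluoromethanesulfonate, via lithium enolate 23 (not isolated)
Conditions: MeLi (1.05 equiv), THF, 0 °C; PhNTf2 (1.2 equiv), −78 °C → rt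
Reagents that add atoms: N-phenylbis(trifluoromethanesulfonimide), FC(F)(F)S(=O)(=O)N(c1ccccc1)S(=O)(=O)C(F)(F)F
Why: Methyllithium cleaves only the enol Si–O bond to give the regiodefined lithium enolate, which is O-triflated without equilibration; the hindered alkyl silyl ethers survive.

Step 16
Reactants: 24 4,6-bis(trimethylsilyloxy)dauc-8-en-9-yl trifluoromethanesulfonate
Product: 26 (1R,4R,5S,6S)-dauc-8-ene-4,6-diol, via bis(trimethylsilyl) ether 25 (not isolated)
Conditions: Pd(OAc)2 (5 mol %), PPh3 (10 mol %), Bu3N (3 equiv), HCO2H (2 equiv), DMF, 60 °C; then Bu4NF (3 equiv), rt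
Reagents that add atoms: none
Why: Palladium-catalysed formate reduction of the enol triflate (oxidative addition to zerovalent palladium, formate exchange, loss of CO2, C–H reductive elimination) gives the C8=C9 alkene without migration; fluoride then frees both hydroxyls in the same flask.

Step 17
Reactants: 26 (1R,4R,5S,6S)-dauc-8-ene-4,6-diol, 27 2,2-dimethyl-4H-1,3-benzodioxin-4-one
Product: 28 [(3R,3aS,4S,8aR)-3-hydroxy-6,8a-dimethyl-3-(propan-2-yl)-1,2,3,3a,4,5,8,8a-octahydroazulen-4-yl] 2-hydroxybenzoate (target)
Conditions: NaN(SiMe3)2 (1.2 equiv), THF, 0 °C; 27 (1.3 equiv), 0 °C → rt; aq. NH4Cl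
Reagents that add atoms: 2,2-dimethyl-4H-1,3-benzodioxin-4-one (27), CC1(C)OC(=O)c2ccccc2O1
Why: The secondary C6 alkoxide adds to the carbonyl of the salicylic acid acetonide and the adduct collapses with loss of acetone to the salicylate phenoxide (alkoxide transesterification of a benzodioxinone), so no phenol protecting group is needed; the tertiary C4 oxygen is too hindered to be acylated.

## Compound list

1 | (S)-terpinen-4-ol [(1S)-4-methyl-1-(propan-2-yl)cyclohex-3-en-1-ol] | CC1=CC[C@](O)(C(C)C)CC1 | starting material
2 | (S)-terpinen-4-ol triethylsilyl ether | CC1=CC[C@](O[Si](CC)(CC)CC)(C(C)C)CC1 | intermediate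
3 | ozonide of 2 (1,2,4-trioxolane across the former alkene carbons) | CC12OOC(O1)C[C@](O[Si](CC)(CC)CC)(C(C)C)CC2 | intermediate
4 | (3S)-6-oxo-3-(propan-2-yl)-3-(triethylsilyloxy)heptanal | CC(=O)CC[C@@](CC=O)(O[Si](CC)(CC)CC)C(C)C | intermediate
5 | (5R)-2-methyl-5-(propan-2-yl)-5-(triethylsilyloxy)cyclopent-1-ene-1-carbaldehyde | O=CC1=C(C)CC[C@@]1(O[Si](CC)(CC)CC)C(C)C | intermediate
6 | 2-methylallylmagnesium chloride | CC(=C)C[Mg]Cl | starting material
7 | B-(2-methylallyl)diisopinocampheylborane, (+)-α-pinene series | CC(=C)CB([C@@H]1C[C@@H]2C[C@H]([C@H]1C)C2(C)C)[C@@H]1C[C@@H]2C[C@H]([C@H]1C)C2(C)C | intermediate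
8 | diisopinocampheylborinate of 9 | CC(=C)C[C@H](OB([C@@H]1C[C@@H]2C[C@H]([C@H]1C)C2(C)C)[C@@H]1C[C@@H]2C[C@H]([C@H]1C)C2(C)C)C1=C(C)CC[C@@]1(O[Si](CC)(CC)CC)C(C)C | intermediate
9 | (1S)-3-methyl-1-[(5R)-2-methyl-5-(propan-2-yl)-5-(triethylsilyloxy)cyclopent-1-en-1-yl]but-3-en-1-ol | CC(=C)C[C@H](O)C1=C(C)CC[C@@]1(O[Si](CC)(CC)CC)C(C)C | intermediate
10 | B-alkyl-9-BBN adduct of 9 (boron on the terminal carbon, C8 epimers) | CC(CB1C2CCCC1CCC2)C[C@H](O)C1=C(C)CC[C@@]1(O[Si](CC)(CC)CC)C(C)C | intermediate
11 | (4S)-2-methyl-4-[(5R)-2-methyl-5-(propan-2-yl)-5-(triethylsilyloxy)cyclopent-1-en-1-yl]butane-1,4-diol (C8 epimers) | OCC(C)C[C@H](O)C1=C(C)CC[C@@]1(O[Si](CC)(CC)CC)C(C)C | intermediate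
12 | lactol of 11 (5-substituted 3-methyloxolan-2-ol) | CC1C[C@H](OC1O)C1=C(C)CC[C@@]1(O[Si](CC)(CC)CC)C(C)C | intermediate
13 | (5S)-3-methyl-5-[(5R)-2-methyl-5-(propan-2-yl)-5-(triethylsilyloxy)cyclopent-1-en-1-yl]oxolan-2-one (C8 epimers) | CC1C[C@H](OC1=O)C1=C(C)CC[C@@]1(O[Si](CC)(CC)CC)C(C)C | intermediate
14 | (5S)-3-methyl-2-methylidene-5-[(5R)-2-methyl-5-(propan-2-yl)-5-(triethylsilyloxy)cyclopent-1-en-1-yl]oxolane (C8 epimers) | C=C1O[C@@H](CC1C)C1=C(C)CC[C@@]1(O[Si](CC)(CC)CC)C(C)C | intermediate
15 | (1R,4R)-4-(triethylsilyloxy)dauc-5-en-9-one (C9 ketone, C5=C6 alkene, C8 epimers) | CC1CC=C2[C@](O[Si](CC)(CC)CC)(C(C)C)CC[C@]2(C)CC1=O | intermediate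
16 | borane adduct of 15 (formal monomer: C6–BH2, C9–O–BH2) | CC1C(OB)C[C@@]2(C)CC[C@@](O[Si](CC)(CC)CC)(C(C)C)C2C(B)C1 | intermediate
17 | 4-O-triethylsilyldaucane-4,6,9-triol (mixture at C5, C6, C8, C9) | CC1C(O)C[C@@]2(C)CC[C@@](O[Si](CC)(CC)CC)(C(C)C)C2C(O)C1 | intermediate
18 | daucane-4,6,9-triol (mixture at C5, C6, C8, C9) | CC1C(O)C[C@@]2(C)CC[C@@](O)(C(C)C)C2C(O)C1 | intermediate
19 | 4-hydroxydaucane-6,9-dione (C5 and C8 epimers) | CC1C(=O)C[C@@]2(C)CC[C@@](O)(C(C)C)C2C(=O)C1 | intermediate
20 | trans-fused 4-hydroxydaucane-6,9-dione (H5 anti to C1 methyl, C8 epimers) | CC1C(=O)C[C@@]2(C)CC[C@@](O)(C(C)C)[C@@H]2C(=O)C1 | intermediate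
21 | (1R,4R,5S,6S)-4,6-dihydroxydaucan-9-one (C8 epimers) | CC1C(=O)C[C@@]2(C)CC[C@@](O)(C(C)C)[C@@H]2[C@@H](O)C1 | intermediate
22 | 4,6,9-tris(trimethylsilyloxy)dauc-8-ene | CC1=C(O[Si](C)(C)C)C[C@@]2(C)CC[C@@](O[Si](C)(C)C)(C(C)C)[C@@H]2[C@@H](O[Si](C)(C)C)C1 | intermediate
23 | lithium C8=C9 enolate of the bis(trimethylsilyl) ether of 21 | CC1=C([O-])C[C@@]2(C)CC[C@@](O[Si](C)(C)C)(C(C)C)[C@@H]2[C@@H](O[Si](C)(C)C)C1.[Li+] | intermediate
24 | 4,6-bis(trimethylsilyloxy)dauc-8-en-9-yl trifluoromethanesulfonate | CC1=C(OS(=O)(=O)C(F)(F)F)C[C@@]2(C)CC[C@@](O[Si](C)(C)C)(C(C)C)[C@@H]2[C@@H](O[Si](C)(C)C)C1 | intermediate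
25 | 4,6-bis(trimethylsilyl) ether of 26 | CC1=CC[C@@]2(C)CC[C@@](O[Si](C)(C)C)(C(C)C)[C@@H]2[C@@H](O[Si](C)(C)C)C1 | intermediate
26 | (1R,4R,5S,6S)-dauc-8-ene-4,6-diol | CC1=CC[C@@]2(C)CC[C@@](O)(C(C)C)[C@@H]2[C@@H](O)C1 | intermediate
27 | 2,2-dimethyl-4H-1,3-benzodioxin-4-one | CC1(C)OC(=O)c2ccccc2O1 | starting material
28 | [(3R,3aS,4S,8aR)-3-hydroxy-6,8a-dimethyl-3-(propan-2-yl)-1,2,3,3a,4,5,8,8a-octahydroazulen-4-yl] 2-hydroxybenzoate | CC1=CC[C@@]2(C)CC[C@@](O)(C(C)C)[C@@H]2[C@@H](OC(=O)c2ccccc2O)C1 | target

## Step count and least certain steps

Total step count: 17. Longest linear sequence: 17 steps, from 1 to 28; 6 and 27 enter in steps 4 and 17.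

**Step 8 (key step).** The most likely failure is proton-catalysed migration of the exocyclic double bond of 14 into the oxolane ring, which removes the allyl vinyl ether. The second is a rearrangement too slow to outrun thermal decomposition, because the bond forms at a fully substituted carbon on the face carrying the isopropyl group. The fallback leaves the purely thermal regime for an aluminium-promoted rearrangement with reduction in the flask. It sets out from 14: i-Bu3Al in CH2Cl2 at −78 → 0 °C should trigger the shift at low temperature and reduce the nascent ketone by hydride transfer to the C9 alcohol F1. F1 is then treated with BH3·THF and NaOH/H2O2 as in step 9, which returns to the route at 17. The C1 configuration of F1 would have to be confirmed, because the aluminium-bound transition state is more polar.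

**Step 4.** The aldehyde is flanked by a tetrasubstituted alkene and quaternary C4, so slow addition and eroded facial selectivity (a mismatched pairing with C4) are the likely problems. The fallback moves stereocontrol from C–C bond formation to a carbonyl reduction. It sets out from 5: direct addition of 6 (THF, −78 °C) should give 9 with its C6 epimer F2. The mixture is oxidised with Dess–Martin periodinane to the β,γ-unsaturated ketone F3, which is reduced with catecholborane and (R)-2-methyl-CBS-oxazaborolidine at −78 °C. This should give the (6S) alcohol and returns at 9.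

**Step 12.** A tertiary β-hydroxy ketone is held in base, so retro-aldol opening of the cyclopentane or dehydration across C4–C5 may compete with epimerisation. The fallback changes the order so that equilibration is done with no free β-hydroxyl. It sets out from 17: Dess–Martin oxidation should give the 4-silyloxy dione F4, DBU should epimerise C5 to the trans-fused silyl ether F5 (no alkoxide can form), and HF·pyridine in THF removes the silyl group under weakly acidic conditions, returning at 20.

**Step 14.** Two processes threaten it: incomplete regiocontrol of enolisation (some enol ether toward C10), and silylation of the transannular hemiketal that the C6 hydroxyl can form with the C9 ketone. The fallback adds a stage that only the wanted regioisomer can pass. It sets out from 22: Pd(OAc)2 in MeCN (Saegusa–Ito oxidation) should dehydrogenate only the C8 enol ether to the enone F6, because the regioisomer has no β-hydrogen at quaternary C1. Conjugate reduction of F6 with LiBH(s-Bu)3 at −78 °C gives the C8=C9 enolate alone, and trapping with PhNTf2 returns at 24.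

**Step 17.** Acylation of the hindered C6 alkoxide may be slow, so ester migration toward O4 or oligomerisation of the ring-opened salicylate could take over. The fallback uses an electrophilic acyl donor with a masked phenol. It sets out from 26: 2-acetoxybenzoyl chloride, pyridine and DMAP in CH2Cl2 should give the O-acetylsalicylate F7, and K2CO3 in MeOH at 0 °C removes the far more labile phenolic acetate, returning at 28.

## Further compounds

F1 | step 8 | (1R,4R)-4-(triethylsilyloxy)dauc-5-en-9-ol (C8, C9 epimers) | CC1CC=C2[C@](O[Si](CC)(CC)CC)(C(C)C)CC[C@]2(C)CC1O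
F2 | step 4 | (1R)-3-methyl-1-[(5R)-2-methyl-5-(propan-2-yl)-5-(triethylsilyloxy)cyclopent-1-en-1-yl]but-3-en-1-ol (C6 epimer of 9) | CC(=C)C[C@@H](O)C1=C(C)CC[C@@]1(O[Si](CC)(CC)CC)C(C)C
F3 | step 4 | 3-methyl-1-[(5R)-2-methyl-5-(propan-2-yl)-5-(triethylsilyloxy)cyclopent-1-en-1-yl]but-3-en-1-one | CC(=C)CC(=O)C1=C(C)CC[C@@]1(O[Si](CC)(CC)CC)C(C)C
F4 | step 12 | 4-(triethylsilyloxy)daucane-6,9-dione (C5 and C8 epimers) | CC1C(=O)C[C@@]2(C)CC[C@@](O[Si](CC)(CC)CC)(C(C)C)C2C(=O)C1
F5 | step 12 | trans-fused 4-(triethylsilyloxy)daucane-6,9-dione | CC1C(=O)C[C@@]2(C)CC[C@@](O[Si](CC)(CC)CC)(C(C)C)[C@@H]2C(=O)C1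
F6 | step 14 | 4,6-bis(trimethylsilyloxy)dauc-7-en-9-one | CC=1C(=O)C[C@@]2(C)CC[C@@](O[Si](C)(C)C)(C(C)C)[C@@H]2[C@@H](O[Si](C)(C)C)C=1
F7 | step 17 | 6-O-(2-acetoxybenzoate) of 26 | CC1=CC[C@@]2(C)CC[C@@](O)(C(C)C)[C@@H]2[C@@H](OC(=O)c2ccccc2OC(C)=O)C1
A1 | alternative 1 | (R)-3-methyl-1-(propan-2-yl)cyclopent-2-en-1-ol | O[C@@]1(C(C)C)CCC(C)=C1
A2 | alternative 1 | (bromomethyl)dimethylsilyl ether of A1 | BrC[Si](C)(C)O[C@@]1(C(C)C)CCC(C)=C1
A3 | alternative 1 | cis-fused oxasilolane cyclopentane with allyl and methyl on C1 | C=CC[C@@]1(C)CC[C@]2(C(C)C)O[Si](C)(C)C[C@H]12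
A4 | alternative 2 | trans-fused decalin 4,5-epoxy-6-ol with C8=C9 alkene | CC1=CC[C@@]2(C)CC[C@]3(C(C)C)O[C@@H]3[C@]2(O)C1
A5 | alternative 2 | trans-fused 4-hydroxydauc-8-en-6-one | CC1=CC[C@@]2(C)CC[C@@](O)(C(C)C)[C@@H]2C(=O)C1
A6 | alternative 3 | 1-[(7R)-7-(tert-butyldimethylsilyloxy)-2,5-dimethylcyclohepta-1,4-dien-1-yl]prop-2-en-1-one | C=CC(=O)C1=C(C)CC=C(C)C[C@H]1O[Si](C)(C)C(C)(C)C
A7 | alternative 3 | bicyclic C4 ketone with C5=C6 silyl enol ether and C8=C9 alkene | CC1=CC[C@@]2(C)CCC(=O)C2=C(O[Si](C)(C)C(C)(C)C)C1
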